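**Retrosynthetic overview**
- Ring C is closed last. The target comes from its pentakis-MOM ether, built by Claisen–Schmidt condensation of a ring-A 2-hydroxyacetophenone with a ring-B aldehyde and oxa-Michael closure; a catalyst-controlled transfer hydrogenation then removes the 2R epimer.
- The acetyl group reaches ring A by photo-Fries shift of an aryl acetate whose oxygen lies para to the side chain. That oxygen becomes O1, so the side chain can only end up at C6.
- Key disconnection: the C6–C1'' bond, made by nickel/photoredox deoxygenative coupling in which (R)-lavandulol itself releases the primary lavandulyl radical onto an aryl bromide flanked by two acetal ethers.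
- Rings A and B are both carried from resorcinol through one bromophenol (ortho-lithiation/bromination, then meta C–H borylation/oxidation for the third oxygen).
- (R)-Lavandulol comes from enantioselective α-prenylation of the dienediolate of 3-methylbut-3-enoic acid, then hydride reduction.

Assumption: the chiral lithium amide of step 1 is taken to shield the same enediolate face as in its arylacetic acid alkylations (isopropenyl in the place of aryl); if the antipodal acid forms, the mirror-image amine is used.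

**Route**

Step 1
Reactants: 1 3-methylbut-3-enoic acid; 2 1-bromo-3-methylbut-2-ene (prenyl bromide)
Product: 4 (2R)-5-methyl-2-(prop-1-en-2-yl)hex-4-enoic acid [(R)-lavandulic acid], via dilithium dienediolate 3 (not isolated)
Conditions: N,N'-bis[(1S)-1-phenyl-2-(piperidin-1-yl)ethyl]propane-1,3-diamine (1.05 equiv), n-BuLi (4 equiv), THF, 0 °C; 1; then −78 °C, 2; aq HCl (amine recovered by extraction)
Reagents that add atoms: none
Why: Enantioselective enediolate alkylation with a chiral lithium amide as traceless auxiliary: dienediolate 3 reacts at its α-carbon with the allylic bromide on the face left open in the mixed aggregate, which sets the side-chain stereocentre as R.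

Step 2
Reactants: 4 (2R)-5-methyl-2-(prop-1-en-2-yl)hex-4-enoic acid
Product: 5 (2R)-5-methyl-2-(prop-1-en-2-yl)hex-4-en-1-ol [(R)-lavandulol]
Conditions: LiAlH4, Et2O, 0 °C to rt; Fieser work-up
Reagents that add atoms: none
Why: Hydride reduction of the acid, which reacts as its carboxylate salt so the α-stereocentre cannot epimerise and the alkenes stay untouched.

Step 3
Reactants: 6 benzene-1,3-diol (resorcinol)
Product: 7 1,3-bis(methoxymethoxy)benzene
Conditions: MOMCl (2.5 equiv), iPr2NEt, CH2Cl2, 0 °C to rt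
Reagents that add atoms: chloro(methoxy)methane (MOMCl), COCCl
Why: Double Williamson-type O-alkylation with the reactive α-chloro ether gives the bis-acetal that directs the later lithiation and survives base, organolithium, light and transfer hydrogenation.

Step 4
Reactants: 7 1,3-bis(methoxymethoxy)benzene
Product: 9 2-bromo-1,3-bis(methoxymethoxy)benzene, via aryllithium 8 (not isolated)
Conditions: n-BuLi, THF, 0 °C to rt, 1 h; BrCl2C–CCl2Br, −78 °C to rt
Reagents that add atoms: 1,2-dibromo-1,1,2,2-tetrachloroethane, BrC(Cl)(Cl)C(Cl)(Cl)Br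
Why: Directed ortho-metalation removes the doubly chelated C2–H between the two MOM ethers, and the aryllithium takes bromine from the polyhaloethane.

Step 5
Reactants: 9 2-bromo-1,3-bis(methoxymethoxy)benzene
Product: 11 4-bromo-3,5-bis(methoxymethoxy)phenol, via arylboronic pinacol ester 10 (not isolated)
Conditions: [Ir(OMe)(cod)]2 (1.5 mol%), 4,4'-di-tert-butyl-2,2'-bipyridine (3 mol%), B2pin2, THF, 80 °C; then KHSO5 (oxone), acetone/H2O, rt, 10 min
Reagents that add atoms: potassium peroxymonosulfate KHSO5, [K+].[O-]S(=O)(=O)OO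
Why: Sterically governed iridium-catalysed C–H borylation occurs only at the C–H with no ortho substituent (para to bromine), and one-pot oxidation of the C–B bond gives the phenol with the bromide and acetals intact.

Step 6
Reactants: 11 4-bromo-3,5-bis(methoxymethoxy)phenol
Product: 12 2-bromo-1,3,5-tris(methoxymethoxy)benzene
Conditions: MOMCl, iPr2NEt, CH2Cl2, 0 °C to rt
Reagents that add atoms: chloro(methoxy)methane (MOMCl), COCCl
Why: Routine MOM ether formation at the free phenol completes the protection of ring B.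

Step 7
Reactants: 12 2-bromo-1,3,5-tris(methoxymethoxy)benzene; 13 N,N-dimethylformamide
Product: 15 2,4,6-tris(methoxymethoxy)benzaldehyde, via aryllithium 14 (not isolated)
Conditions: n-BuLi, THF, −78 °C, 15 min; 13, −78 to 0 °C; H2O
Reagents that add atoms: none
Why: Bromine–lithium exchange gives an aryllithium stabilised by two flanking acetal oxygens, which is formylated by DMF (Bouveault reaction).

Step 8
Reactants: 11 4-bromo-3,5-bis(methoxymethoxy)phenol; 16 acetic anhydride
Product: 17 4-bromo-3,5-bis(methoxymethoxy)phenyl acetate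
Conditions: pyridine, DMAP (cat.), CH2Cl2, rt
Reagents that add atoms: none
Why: O-acylation masks the phenol for the coupling, lowers the electron density of the aryl bromide and installs the acetyl group that step 10 moves onto carbon.

Step 9
Reactants: 17 4-bromo-3,5-bis(methoxymethoxy)phenyl acetate; 5 (2R)-5-methyl-2-(prop-1-en-2-yl)hex-4-en-1-ol (1.7 equiv)
Product: 19 4-[(2S)-5-methyl-2-(prop-1-en-2-yl)hex-4-en-1-yl]-3,5-bis(methoxymethoxy)phenyl acetate, via benzoxazoline alcohol adduct 18 (not isolated)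
Conditions: 5, 5,7-di-tert-butyl-3-phenylbenzoxazolium tetrafluoroborate (1.6 equiv), pyridine, MTBE, rt, 15 min; filtrate added to 17, Ir(ppy)2(dtbbpy)PF6 (1.5 mol%), NiBr2(dtbbpy) (10 mol%), quinuclidine, DMA, 450 nm LEDs, rt
Reagents that add atoms: none
Why: Metallaphotoredox deoxygenative arylation: the excited iridium photocatalyst oxidises adduct 18, deprotonation and β-scission expel the benzoxazolone and the primary lavandulyl radical, and this radical is captured by the aryl nickel bromide formed from 17 and zerovalent nickel and coupled by reductive elimination; the stereocentre is β to the radical and is untouched (its descriptor changes to S only by priority), the competing 1,2-vinyl shift is slow, and the flanking groups are small alkoxy groups.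

Step 10
Reactants: 19 4-[(2S)-5-methyl-2-(prop-1-en-2-yl)hex-4-en-1-yl]-3,5-bis(methoxymethoxy)phenyl acetate
Product: 20 1-{6-hydroxy-2,4-bis(methoxymethoxy)-3-[(2S)-5-methyl-2-(prop-1-en-2-yl)hex-4-en-1-yl]phenyl}ethan-1-one
Conditions: hν (254 nm, quartz), degassed cyclohexane (0.01 M), rt; recovered phenol re-acetylated
Reagents that add atoms: none
Why: Photo-Fries rearrangement: homolysis of the aryl O–acyl bond, in-cage recombination of the acetyl and aryloxyl radicals at an ortho carbon (para is blocked, the two ortho sites are equivalent) and tautomerisation give the hydrogen-bonded, photostable ketone under neutral conditions that spare acetals and alkenes.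

Step 11
Reactants: 20 1-{6-hydroxy-2,4-bis(methoxymethoxy)-3-[(2S)-5-methyl-2-(prop-1-en-2-yl)hex-4-en-1-yl]phenyl}ethan-1-one; 15 2,4,6-tris(methoxymethoxy)benzaldehyde
Product: 22 (2RS)-5,7-bis(methoxymethoxy)-6-[(2S)-5-methyl-2-(prop-1-en-2-yl)hex-4-en-1-yl]-2-[2,4,6-tris(methoxymethoxy)phenyl]-2,3-dihydro-4H-chromen-4-one (about 1:1 mixture of C2 epimers), via chalcone 21 (not isolated)
Conditions: KOH (50% aq), EtOH, rt, 48 h; then AcOH to pH 7, NaOAc, reflux
Reagents that add atoms: none
Why: Claisen–Schmidt condensation gives the E-chalcone and buffered heating closes ring C by oxa-Michael addition of the only free phenol, which fixes the side chain at C6; C2 forms without control.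

Step 12
Reactants: 22 C2-epimer mixture of the pentakis-MOM flavanone
Product: 23 (2S)-5,7-bis(methoxymethoxy)-6-[(2S)-5-methyl-2-(prop-1-en-2-yl)hex-4-en-1-yl]-2-[2,4,6-tris(methoxymethoxy)phenyl]-2,3-dihydro-4H-chromen-4-one
Conditions: RhCl(C5Me5)[(R,R)-TsDPEN] (1 mol%), HCO2H/Et3N (5:2), EtOAc, rt, stopped at 50–55% conversion; chromatography
Reagents that add atoms: none
Why: Noyori-type asymmetric transfer hydrogenation used as a kinetic resolution: the (R,R)-catalyst delivers hydride to the face that gives the 4R alcohol, which is the favoured cis addition only for the 2R epimer, so that epimer is reduced to the flavan-4-ol and the 2S ketone is recovered; the distant side-chain centre has no influence.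

Step 13
Reactants: 23 (2S)-pentakis-MOM flavanone
Product: 24 (2S)-5,7-dihydroxy-6-[(2S)-5-methyl-2-(prop-1-en-2-yl)hex-4-en-1-yl]-2-(2,4,6-trihydroxyphenyl)-2,3-dihydro-4H-chromen-4-one
Conditions: HCl (3 M aq)/MeOH, 40 °C, monitored closely
Reagents that add atoms: none
Why: Acid-catalysed transacetalisation of the five MOM ethers to dimethoxymethane, under mild conditions chosen to limit addition of the flanking phenols to the side-chain alkenes and ring-opening epimerisation at C2.

**Compound list**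
1 | 3-methylbut-3-enoic acid | C=C(C)CC(=O)O | starting material
2 | 1-bromo-3-methylbut-2-ene | CC(C)=CCBr | starting material
3 | dilithium 3-methylbuta-1,3-diene-1,1-diolate | C=C(C)C=C(O[Li])O[Li] | intermediate
4 | (2R)-5-methyl-2-(prop-1-en-2-yl)hex-4-enoic acid | C=C(C)[C@@H](CC=C(C)C)C(=O)O | intermediate
5 | (2R)-5-methyl-2-(prop-1-en-2-yl)hex-4-en-1-ol | C=C(C)[C@@H](CC=C(C)C)CO | intermediate
6 | benzene-1,3-diol | Oc1cccc(O)c1 | starting material
7 | 1,3-bis(methoxymethoxy)benzene | COCOc1cccc(OCOC)c1 | intermediate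
8 | [2,6-bis(methoxymethoxy)phenyl]lithium | [Li]c1c(OCOC)cccc1OCOC | intermediate
9 | 2-bromo-1,3-bis(methoxymethoxy)benzene | COCOc1cccc(OCOC)c1Br | intermediate
10 | 2-[4-bromo-3,5-bis(methoxymethoxy)phenyl]-4,4,5,5-tetramethyl-1,3,2-dioxaborolane | COCOc1cc(B2OC(C)(C)C(C)(C)O2)cc(OCOC)c1Br | intermediate
11 | 4-bromo-3,5-bis(methoxymethoxy)phenol | COCOc1cc(O)cc(OCOC)c1Br | intermediate
12 | 2-bromo-1,3,5-tris(methoxymethoxy)benzene | COCOc1cc(OCOC)c(Br)c(OCOC)c1 | intermediate
13 | N,N-dimethylformamide | CN(C)C=O | starting material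
14 | [2,4,6-tris(methoxymethoxy)phenyl]lithium | [Li]c1c(OCOC)cc(OCOC)cc1OCOC | intermediate
15 | 2,4,6-tris(methoxymethoxy)benzaldehyde | O=Cc1c(OCOC)cc(OCOC)cc1OCOC | intermediate
16 | acetic anhydride | CC(=O)OC(C)=O | starting material
17 | 4-bromo-3,5-bis(methoxymethoxy)phenyl acetate | CC(=O)Oc1cc(OCOC)c(Br)c(OCOC)c1 | intermediate
18 | 5,7-di-tert-butyl-2-{[(2R)-5-methyl-2-(prop-1-en-2-yl)hex-4-en-1-yl]oxy}-3-phenyl-2,3-dihydro-1,3-benzoxazole (epimers at the aminal carbon) | C=C(C)[C@@H](CC=C(C)C)COC1Oc2c(C(C)(C)C)cc(C(C)(C)C)cc2N1c1ccccc1 | intermediate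
19 | 4-[(2S)-5-methyl-2-(prop-1-en-2-yl)hex-4-en-1-yl]-3,5-bis(methoxymethoxy)phenyl acetate | C=C(C)[C@@H](CC=C(C)C)Cc1c(OCOC)cc(OC(C)=O)cc1OCOC | intermediate
20 | 1-{6-hydroxy-2,4-bis(methoxymethoxy)-3-[(2S)-5-methyl-2-(prop-1-en-2-yl)hex-4-en-1-yl]phenyl}ethan-1-one | C=C(C)[C@@H](CC=C(C)C)Cc1c(OCOC)cc(O)c(C(C)=O)c1OCOC | intermediate
21 | (2E)-1-{6-hydroxy-2,4-bis(methoxymethoxy)-3-[(2S)-5-methyl-2-(prop-1-en-2-yl)hex-4-en-1-yl]phenyl}-3-[2,4,6-tris(methoxymethoxy)phenyl]prop-2-en-1-one | C=C(C)[C@@H](CC=C(C)C)Cc1c(OCOC)cc(O)c(C(=O)/C=C/c2c(OCOC)cc(OCOC)cc2OCOC)c1OCOC | intermediate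
22 | (2RS)-5,7-bis(methoxymethoxy)-6-[(2S)-5-methyl-2-(prop-1-en-2-yl)hex-4-en-1-yl]-2-[2,4,6-tris(methoxymethoxy)phenyl]-2,3-dihydro-4H-chromen-4-one | C=C(C)[C@@H](CC=C(C)C)Cc1c(OCOC)cc2c(c1OCOC)C(=O)CC(c1c(OCOC)cc(OCOC)cc1OCOC)O2 | intermediate
23 | (2S)-5,7-bis(methoxymethoxy)-6-[(2S)-5-methyl-2-(prop-1-en-2-yl)hex-4-en-1-yl]-2-[2,4,6-tris(methoxymethoxy)phenyl]-2,3-dihydro-4H-chromen-4-one | C=C(C)[C@@H](CC=C(C)C)Cc1c(OCOC)cc2c(c1OCOC)C(=O)C[C@@H](c1c(OCOC)cc(OCOC)cc1OCOC)O2 | intermediate
24 | (2S)-5,7-dihydroxy-6-[(2S)-5-methyl-2-(prop-1-en-2-yl)hex-4-en-1-yl]-2-(2,4,6-trihydroxyphenyl)-2,3-dihydro-4H-chromen-4-one | C=C(C)[C@@H](CC=C(C)C)Cc1c(O)cc2c(c1O)C(=O)C[C@@H](c1c(O)cc(O)cc1O)O2 | target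

**Count and risks**
Total: 13 steps. Longest linear sequence: 9 steps (3, 4, 5, 8, 9, 10, 11, 12, 13); steps 1–2 and 6–7 are side branches.

Step 9 is the most likely to fail, because oxidative addition at a bromide with two ortho alkoxy groups may be slow, leaving reduced arene and radical dimer. The fallback sets out from 11 and 5 and comes back at 19. Phenol 11 is silylated (TIPSCl, imidazole, DMF) to [4-bromo-3,5-bis(methoxymethoxy)phenoxy]tri(propan-2-yl)silane F1, and 5 is converted (CBr4, PPh3, CH2Cl2, 0 °C) into (3R)-3-(bromomethyl)-2,6-dimethylhepta-1,5-diene F2. Bromine–lithium exchange on F1 (n-BuLi, THF, −78 °C) gives {2,6-bis(methoxymethoxy)-4-[tri(propan-2-yl)silyloxy]phenyl}lithium F3, and MgBr2·OEt2 turns it into the arylmagnesium bromide F4. Slow addition of F4 to F2 with Fe(acac)3 (5 mol%) and TMEDA in THF at 0 °C gives tri(propan-2-yl){4-[(2S)-5-methyl-2-(prop-1-en-2-yl)hex-4-en-1-yl]-3,5-bis(methoxymethoxy)phenoxy}silane F5. This iron-catalysed Kumada-type alkylation forms the same lavandulyl radical by bromine abstraction at low-valent iron and tolerates two ortho substituents on the aryl partner. TBAF in THF then releases 4-[(2S)-5-methyl-2-(prop-1-en-2-yl)hex-4-en-1-yl]-3,5-bis(methoxymethoxy)phenol F6 as its ammonium salt, which is acetylated in the same flask with Ac2O to give 19.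

Step 10 may give low conversion or mainly free phenol by radical escape. The fallback sets out from 19 and comes back at 20. Acetate 19 is cleaved (K2CO3, MeOH, 0 °C) to the phenol F6. Magnesium-mediated ortho-formylation (MgCl2, Et3N, paraformaldehyde, MeCN, reflux) gives 6-hydroxy-2,4-bis(methoxymethoxy)-3-[(2S)-5-methyl-2-(prop-1-en-2-yl)hex-4-en-1-yl]benzaldehyde F7. MeMgBr (2.2 equiv, THF, 0 °C) gives 2-(1-hydroxyethyl)-3,5-bis(methoxymethoxy)-4-[(2S)-5-methyl-2-(prop-1-en-2-yl)hex-4-en-1-yl]phenol F8 as a mixture of carbinol epimers, and MnO2 (CH2Cl2, rt) oxidises it to 20.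

Step 13 risks chroman formation from the side-chain alkenes and the flanking phenols, and epimerisation at C2 once the ring-B phenols are free in protic acid. The fallback sets out from 23 and comes back at 24. TESOTf and 2,2'-bipyridyl (CH2Cl2, 0 °C) exchange each aryl MOM ether for a silyl ether without protic acid, giving (2S)-6-[(2S)-5-methyl-2-(prop-1-en-2-yl)hex-4-en-1-yl]-5,7-bis(triethylsilyloxy)-2-[2,4,6-tris(triethylsilyloxy)phenyl]-2,3-dihydro-4H-chromen-4-one F9. KHF2 in MeOH at rt then frees the five phenols under near-neutral conditions to give 24.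

**Further compounds**
F1 | step 9 | [4-bromo-3,5-bis(methoxymethoxy)phenoxy]tri(propan-2-yl)silane | CC(C)[Si](Oc1cc(OCOC)c(Br)c(OCOC)c1)(C(C)C)C(C)C
F2 | step 9 | (3R)-3-(bromomethyl)-2,6-dimethylhepta-1,5-diene | C=C(C)[C@@H](CC=C(C)C)CBr
F3 | step 9 | {2,6-bis(methoxymethoxy)-4-[tri(propan-2-yl)silyloxy]phenyl}lithium | [Li]c1c(OCOC)cc(O[Si](C(C)C)(C(C)C)C(C)C)cc1OCOC
F4 | step 9 | {2,6-bis(methoxymethoxy)-4-[tri(propan-2-yl)silyloxy]phenyl}magnesium bromide | Br[Mg]c1c(OCOC)cc(O[Si](C(C)C)(C(C)C)C(C)C)cc1OCOC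
F5 | step 9 | tri(propan-2-yl){4-[(2S)-5-methyl-2-(prop-1-en-2-yl)hex-4-en-1-yl]-3,5-bis(methoxymethoxy)phenoxy}silane | C=C(C)[C@@H](CC=C(C)C)Cc1c(OCOC)cc(O[Si](C(C)C)(C(C)C)C(C)C)cc1OCOC
F6 | step 9 | 4-[(2S)-5-methyl-2-(prop-1-en-2-yl)hex-4-en-1-yl]-3,5-bis(methoxymethoxy)phenol | C=C(C)[C@@H](CC=C(C)C)Cc1c(OCOC)cc(O)cc1OCOC
F7 | step 10 | 6-hydroxy-2,4-bis(methoxymethoxy)-3-[(2S)-5-methyl-2-(prop-1-en-2-yl)hex-4-en-1-yl]benzaldehyde | C=C(C)[C@@H](CC=C(C)C)Cc1c(OCOC)cc(O)c(C=O)c1OCOC
F8 | step 10 | 2-(1-hydroxyethyl)-3,5-bis(methoxymethoxy)-4-[(2S)-5-methyl-2-(prop-1-en-2-yl)hex-4-en-1-yl]phenol | C=C(C)[C@@H](CC=C(C)C)Cc1c(OCOC)cc(O)c(C(C)O)c1OCOC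
F9 | step 13 | (2S)-6-[(2S)-5-methyl-2-(prop-1-en-2-yl)hex-4-en-1-yl]-5,7-bis(triethylsilyloxy)-2-[2,4,6-tris(triethylsilyloxy)phenyl]-2,3-dihydro-4H-chromen-4-one | C=C(C)[C@@H](CC=C(C)C)Cc1c(O[Si](CC)(CC)CC)cc2c(c1O[Si](CC)(CC)CC)C(=O)C[C@@H](c1c(O[Si](CC)(CC)CC)cc(O[Si](CC)(CC)CC)cc1O[Si](CC)(CC)CC)O2
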